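Late in the theta run, at its last readings, the left-handed substrate and the right-handed substrate were closing. The excess of right-handed substrate, their difference over their sum among what was left, read 15.8% at 5.00 min but 10.2% at 15.0 min. Mirror images have the same energy, so where they pass into each other the excess heads for zero (thermodynamic control), and what I had to watch in the theta flask was the early top (kinetic control).

the same everywhere: left-handed substrate 10 mM; right-handed substrate 10 mM; free catalyst 1.5 mM

| charge | partner | remark | time |
|---|---|---|---|
| theta | 15 mM | the very flask that is asked about, followed so far |  |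
| zeta | 7.5 mM | run made earlier |  |
| flask | 15.0 mM |  | 40 min |

| run | time / min | right-handed substrate / % | left-handed substrate / % | left-handed product / % |
|---|---|---|---|---|
| theta | 1.33 | 47.3 | 39.1 | 8.1 |
| theta | 2.50 | 44.7 | 34.7 | 14.0 |
| theta | 5.00 | 40.3 | 29.3 | 23.5 |
| theta | 8.00 | 35.0 | 26.3 | 31.7 |
| theta | 15.0 | 27.6 | 22.5 | 44.2 |
| zeta | 3.00 | 46.3 | 39.4 | 9.4 |
| zeta | 6.00 | 43.0 | 36.7 | 14.8 |
| zeta | 10.0 | 38.9 | 35.1 | 20.3 |
| zeta | 12.0 | 38.4 | 34.2 | 21.9 |
| zeta | 15.0 | 36.4 | 33.3 | 24.7 |

(readings scatter by 0.3 percentage points)

1. whether the excess of right-handed substrate over left-handed substrate among what is left of the two reaches 80% by 40 min (no / yes)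
2. the highest excess of right-handed substrate over left-handed substrate among what is left of the two up to 40 min

- free catalyst is single-handed; left-handed substrate and right-handed substrate are mirror images of each other, charged as a racemate, each of them at the stated concentration

I asked which given numbers had to be known well. For the top, the limit of 40 min looked unimportant: the theta readings fell after 5.00 min, and the limit stood later than that. Free catalyst I could not test, since both runs held 1.5 mM. Partner mattered: the zeta run, with 7.5 mM against 15 mM, topped at a reading of 8.05% at 3.00 min, half of the highest theta reading.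

So I carried one quantity, the top excess per partner charged at this free catalyst, read from the zeta run as 0.0107 mM⁻¹. It rests on a gap of 6.9 percentage points against a scatter of 0.3 points per reading. For the asked flask it gave 16.1%, which lay below the 80% wanted.

The forecast said no, with a top of 16% (range 15% to 17.5%), and that “the excess keeps falling towards zero”.

The asked flask gave no, with a top of 15.7%.

    partner + catalyst intermediate B → free catalyst + right-handed product (k = 0.680 M⁻¹ s⁻¹)
    2 free catalyst → spent catalyst (k = 3.80 M⁻¹ s⁻¹)
    free catalyst + right-handed substrate ⇌ catalyst intermediate B (K = 69.0 M⁻¹, k = 28.0 M⁻¹ s⁻¹)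
    partner + catalyst intermediate A → free catalyst + left-handed product (k = 1.80 M⁻¹ s⁻¹)
    left-handed substrate ⇌ right-handed substrate (k = 0.00230 s⁻¹)
    free catalyst + left-handed substrate ⇌ catalyst intermediate A (K = 390 M⁻¹, k = 26.0 M⁻¹ s⁻¹)
    free catalyst ⇌ dormant form (K = 0.260, k = 0.00490 s⁻¹)

My 16.1% stood against that 15.7%. At 40.0 min the asked flask held left-handed substrate at 17.8% and right-handed substrate at 18.7%. A neighbour charged with 6.0 mM of partner, its other charges as in the asked flask, reckoned at 6.42%, and it topped at 6.68%. At 40.0 min that neighbour held left-handed substrate at 34.8% and right-handed substrate at 35.0%.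

The readings are calculated from invented constants; the scatter is artificial.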